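**Plan**
- Retrosynthesis: cut the C11–O aryl ether and the C6=C7 unsaturation (back to a 7-hydroxy-8(12)-ene). Then cut, in one event, the C9–C10 bond of ring B and the C4–C5 bond of ring A, and last the C6–C7 bond (ketone enolate plus allylic bromide).
- Enabling feature: C5 is the only CH between the quaternary carbons C4 and C10. With C5 taken out of ring A, C10(Me)–C1–C2–C3(O)–C4(Me2) is the 1,2,2-trimethylcyclopentane of camphoric acid, and C5 is a neopentylic carbinol carbon on C10.
- Forward: (1S,3R)-camphoric acid gives a 3-silyloxy-1-acetylcyclopentane, which is alkylated with a (Z)-allylsilane bromide and reduced at C5. Ionisation at C5 then shifts C4 from C10 to C5, so the five-membered ring becomes ring A, and the new C10 cation closes ring B on the allylsilane, leaving the C8=C12 methylene.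
- End game: SeO2 oxidation at C7, dehydration to the 6,8(12)-diene, desilylation, Mitsunobu ether formation with umbelliferone.
- Stereochemistry: C3 from camphoric acid (retention in the Baeyer–Villiger step); C5 by inversion of a CBS-set carbinol; C10 by capture anti to the departing C4 (relay of the camphoric quaternary centre); C9 from the (Z)-allylsilane through a chair transition state.

Key step: step 12

Remark: the target is read as the 7-umbelliferyl ether of drima-6,8(12)-diene-3α,11-diol, (3R,5R,9S,10S), with 5α-H, 9α-H and 10β-CH3; drimane numbering is used throughout.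

**Step 1**
Reactants: 1 (1S,3R)-(−)-camphoric acid
Product: 2 (1S,5R)-camphoric anhydride (1,8,8-trimethyl-3-oxabicyclo[3.2.1]octane-2,4-dione)
Conditions: Ac2O, reflux
Reagents that add atoms: none
Why: the cis-1,3-diacid closes to the six-membered cyclic anhydride on dehydration with acetic anhydride, and no stereocentre is touched.

**Step 2**
Reactants: 2 camphoric anhydride
Product: 3 (1S,3R)-3-[methoxy(methyl)carbamoyl]-1,2,2-trimethylcyclopentane-1-carboxylic acid
Conditions: MeNH(OMe)·HCl, Et3N, DMAP (cat.), CH2Cl2, 0 °C to rt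
Reagents that add atoms: N,O-dimethylhydroxylamine hydrochloride, CNOC.Cl
Why: aminolysis of the anhydride should take place at the less hindered carbonyl on the secondary carbon, which leaves the neopentylic acid free (regioselective anhydride opening to a Weinreb amide).

**Step 3**
Reactants: 3 Weinreb amide acid
Product: 4 (1S,3R)-3-acetyl-1,2,2-trimethylcyclopentane-1-carboxylic acid
Conditions: MeMgBr (3 equiv), THF, −78 to 0 °C; aq. HCl
Reagents that add atoms: methylmagnesium bromide, C[Mg]Br
Why: Weinreb ketone synthesis, in which the magnesium carboxylate is inert and the chelated tetrahedral intermediate prevents a second addition.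

**Step 4**
Reactants: 4 keto acid
Product: 5 (1S,3R)-3-(acetyloxy)-1,2,2-trimethylcyclopentane-1-carboxylic acid
Conditions: mCPBA, CF3CO2H (cat.), CH2Cl2, rt
Reagents that add atoms: 3-chloroperoxybenzoic acid, OOC(=O)c1cccc(Cl)c1
Why: Baeyer–Villiger oxidation, in which the secondary ring carbon migrates in preference to methyl and with retention, so the C3 oxygen takes the configuration of the camphoric carboxyl group.

**Step 5**
Reactants: 5 acetoxy acid
Product: 6 1-[(1S,3R)-3-hydroxy-1,2,2-trimethylcyclopentyl]ethan-1-one
Conditions: MeLi (5 equiv), Et2O, 0 °C to rt; poured into cold 1 M HCl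
Reagents that add atoms: methyllithium, [Li]C
Why: methyllithium should convert the lithium carboxylate into the methyl ketone through the stable geminal dialkoxide and cleave the acetate in the same operation (ketone synthesis from a carboxylic acid).

**Step 6**
Reactants: 6 hydroxy ketone
Product: 7 1-[(1S,3R)-3-[(tert-butyldimethylsilyl)oxy]-1,2,2-trimethylcyclopentyl]ethan-1-one
Conditions: TBSOTf (1.1 equiv), 2,6-lutidine, CH2Cl2, −78 °C
Reagents that add atoms: tert-butyldimethylsilyl trifluoromethanesulfonate, CC(C)(C)[Si](C)(C)OS(=O)(=O)C(F)(F)F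
Why: silylation of the hindered secondary alcohol with the silyl triflate at low temperature should be faster than enol silylation of the ketone.

**Step 7**
Reactants: 8 2-butyne-1,4-diol
Product: 9 4-[(tert-butyldimethylsilyl)oxy]but-2-yn-1-ol
Conditions: TBSCl (1 equiv), imidazole, diol (3 equiv), DMF, 0 °C
Reagents that add atoms: tert-butyldimethylsilyl chloride, CC(C)(C)[Si](C)(C)Cl
Why: statistical monosilylation of a symmetrical diol used in excess.

**Step 8**
Reactants: 9 monosilylated butynediol
Product: 10 (2Z)-4-[(tert-butyldimethylsilyl)oxy]-2-[(trimethylsilyl)methyl]but-2-en-1-ol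
Conditions: Me3SiCH2MgCl (3 equiv), CuI (10 mol %), Et2O/THF, 0 °C to rt; aq. NH4Cl
Reagents that add atoms: (trimethylsilyl)methylmagnesium chloride, C[Si](C)(C)C[Mg]Cl
Why: copper-catalysed anti-carbomagnesiation of a propargylic alcohol, in which the magnesium alkoxide directs the silylmethyl group to the proximal alkyne carbon and anti addition places CH2SiMe3 cis to CH2OTBS.

**Step 9**
Reactants: 10 allylsilane alcohol
Product: 11 tert-butyl{[(2E)-4-bromo-3-[(trimethylsilyl)methyl]but-2-en-1-yl]oxy}dimethylsilane
Conditions: CBr4, PPh3, 2,6-lutidine, CH2Cl2, 0 °C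
Reagents that add atoms: carbon tetrabromide, BrC(Br)(Br)Br
Why: Appel bromination of the primary allylic alcohol under neutral conditions, which should leave the alkene geometry and the acid-sensitive allylsilane intact.

**Step 10**
Reactants: 7 silyloxy methyl ketone; 11 allylic bromide
Product: 12 (4Z)-6-[(tert-butyldimethylsilyl)oxy]-1-[(1S,3R)-3-[(tert-butyldimethylsilyl)oxy]-1,2,2-trimethylcyclopentyl]-4-[(trimethylsilyl)methyl]hex-4-en-1-one
Conditions: LiN(iPr)2, THF, −78 °C; then 11, DMPU, −78 to −20 °C
Reagents that add atoms: none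
Why: the ketone can enolise only toward its methyl group because the other α-carbon is quaternary, and the lithium enolate is alkylated by the allylic bromide (SN2 enolate alkylation), which forms the C6–C7 bond.

**Step 11**
Reactants: 12 ketone
Product: 13 (1S,4Z)-6-[(tert-butyldimethylsilyl)oxy]-1-[(1S,3R)-3-[(tert-butyldimethylsilyl)oxy]-1,2,2-trimethylcyclopentyl]-4-[(trimethylsilyl)methyl]hex-4-en-1-ol
Conditions: (R)-2-methyl-CBS-oxazaborolidine (0.3 equiv), catecholborane, toluene, −78 to −30 °C
Reagents that add atoms: none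
Why: Corey–Bakshi–Shibata reduction, in which the tert-alkyl group acts as the large and the CH2 chain as the small substituent so that the (R)-catalyst should give the (S)-carbinol at C5, and catecholborane spares the trisubstituted alkene.

**Step 12**
Reactants: 13 (S)-carbinol
Product: 15 3α,11-bis[(tert-butyldimethylsilyl)oxy]drim-8(12)-ene, via C5 triflate 14 (not isolated)
Conditions: Tf2O (1.2 equiv), 2,6-di-tert-butyl-4-methylpyridine (2.5 equiv), CH2Cl2, −78 to −20 °C; aq. NaHCO3
Reagents that add atoms: none
Why: Proposed new method: O-triflation of the neopentylic carbinol puts a leaving group anti-periplanar to the C4–C10 bond (the electron-rich bond between two quaternary carbons), whose 1,2-shift from C10 to C5 (Wagner–Meerwein, cyclopentylcarbinyl to cyclohexyl) inserts C5 into the camphoric ring to make ring A, and the tertiary C10 cation is then taken by C9 of the allylsilane with loss of Me3Si+ to leave the C8=C12 methylene. The closest known reactions are the solvolytic ring enlargement of cyclopentylcarbinyl sulfonates and amines (Demjanov type) and the allylsilane-terminated cation–olefin cyclisations that give albicane skeletons; the relay of the two mirrors the ring enlargement followed by ring closure of the dammarenyl cation in triterpene biosynthesis. Ring A is not closed but enlarged by one atom through the shift, and ring B closes by 6-endo-trig attack of the C8=C9 alkene on the C10 cation through a chair transition state. C5 is set by inversion of the (S)-carbinol (C4 enters anti to the triflate), C10 by capture anti to the departing C4 (inversion of the camphoric quaternary centre, which gives the trans ring fusion), C9 by the (Z)-allylsilane, which places CH2OTBS equatorial, and C3 is not touched. The step needs C4 rather than C1 or the methyl group to migrate, which the higher migratory aptitude of the tertiary carbon, the strain of the C4–C10 bond and the favoured rotamer (H-5 between the two ring bonds, triflate anti to C4) should secure. It also needs capture to outrun proton loss, which the tethered allylsilane and the hindered base should secure.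

**Step 13**
Reactants: 15 bicyclic bis-silyl ether
Product: 16 3α,11-bis[(tert-butyldimethylsilyl)oxy]drim-8(12)-en-7α-ol
Conditions: SeO2 (0.5 equiv), t-BuOOH (3 equiv), CH2Cl2, 0 °C to rt
Reagents that add atoms: selenium dioxide, O=[Se]=O; tert-butyl hydroperoxide, CC(C)(C)OO
Why: Riley allylic oxidation (ene reaction then [2,3]-sigmatropic shift), which on exocyclic methylene decalins should oxidise the ring CH2 at C7 rather than the hindered tertiary C9, give the axial 7α-alcohol and keep the C8=C12 bond.

**Step 14**
Reactants: 16 allylic alcohol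
Product: 17 3α,11-bis[(tert-butyldimethylsilyl)oxy]drima-6,8(12)-diene
Conditions: Martin sulfurane, Ph2S[OC(CF3)2Ph]2 (1.5 equiv), CH2Cl2, 0 °C to rt
Reagents that add atoms: none
Why: Martin sulfurane dehydration by anti elimination of the axial 7α-oxysulfonium group with the axial 6β-hydrogen; C6 is the only neighbour that carries a hydrogen able to give an alkene, so the conjugated 6,8(12)-diene should result.

**Step 15**
Reactants: 17 diene bis-silyl ether
Product: 18 drima-6,8(12)-diene-3α,11-diol
Conditions: Bu4NF (5 equiv), THF, 50 °C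
Reagents that add atoms: none
Why: fluoride cleavage of both silyl ethers under basic conditions that should not isomerise the diene.

**Step 16**
Reactants: 18 diene diol; 19 umbelliferone (7-hydroxy-2H-chromen-2-one)
Product: 20 7-{[(1S,4aR,6R,8aS)-6-hydroxy-5,5,8a-trimethyl-2-methylidene-1,2,4a,5,6,7,8,8a-octahydronaphthalen-1-yl]methoxy}-2H-chromen-2-one (target)
Conditions: PPh3, DIAD (betaine preformed at 0 °C), THF, 0 °C to rt
Reagents that add atoms: none
Why: Mitsunobu etherification with an acidic phenol, in which the primary C11 hydroxyl should react while the axial, neopentylic 3α-hydroxyl does not.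

**Compound list**
1 | (1S,3R)-(−)-camphoric acid | OC(=O)[C@@]1(C)CC[C@@H](C(=O)O)C1(C)C | starting material
2 | (1S,5R)-camphoric anhydride | O=C1OC(=O)[C@@]2(C)CC[C@@H]1C2(C)C | intermediate
3 | (1S,3R)-3-[methoxy(methyl)carbamoyl]-1,2,2-trimethylcyclopentane-1-carboxylic acid | OC(=O)[C@@]1(C)CC[C@@H](C(=O)N(C)OC)C1(C)C | intermediate
4 | (1S,3R)-3-acetyl-1,2,2-trimethylcyclopentane-1-carboxylic acid | OC(=O)[C@@]1(C)CC[C@@H](C(C)=O)C1(C)C | intermediate
5 | (1S,3R)-3-(acetyloxy)-1,2,2-trimethylcyclopentane-1-carboxylic acid | OC(=O)[C@@]1(C)CC[C@@H](OC(C)=O)C1(C)C | intermediate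
6 | 1-[(1S,3R)-3-hydroxy-1,2,2-trimethylcyclopentyl]ethan-1-one | CC(=O)[C@@]1(C)CC[C@@H](O)C1(C)C | intermediate
7 | 1-[(1S,3R)-3-[(tert-butyldimethylsilyl)oxy]-1,2,2-trimethylcyclopentyl]ethan-1-one | CC(=O)[C@@]1(C)CC[C@@H](O[Si](C)(C)C(C)(C)C)C1(C)C | intermediate
8 | 2-butyne-1,4-diol | OCC#CCO | starting material
9 | 4-[(tert-butyldimethylsilyl)oxy]but-2-yn-1-ol | OCC#CCO[Si](C)(C)C(C)(C)C | intermediate
10 | (2Z)-4-[(tert-butyldimethylsilyl)oxy]-2-[(trimethylsilyl)methyl]but-2-en-1-ol | OC/C(=C/CO[Si](C)(C)C(C)(C)C)C[Si](C)(C)C | intermediate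
11 | tert-butyl{[(2E)-4-bromo-3-[(trimethylsilyl)methyl]but-2-en-1-yl]oxy}dimethylsilane | BrC/C(=C/CO[Si](C)(C)C(C)(C)C)C[Si](C)(C)C | intermediate
12 | (4Z)-6-[(tert-butyldimethylsilyl)oxy]-1-[(1S,3R)-3-[(tert-butyldimethylsilyl)oxy]-1,2,2-trimethylcyclopentyl]-4-[(trimethylsilyl)methyl]hex-4-en-1-one | CC(C)(C)[Si](C)(C)OC/C=C(/CCC(=O)[C@@]1(C)CC[C@@H](O[Si](C)(C)C(C)(C)C)C1(C)C)C[Si](C)(C)C | intermediate
13 | (1S,4Z)-6-[(tert-butyldimethylsilyl)oxy]-1-[(1S,3R)-3-[(tert-butyldimethylsilyl)oxy]-1,2,2-trimethylcyclopentyl]-4-[(trimethylsilyl)methyl]hex-4-en-1-ol | CC(C)(C)[Si](C)(C)OC/C=C(/CC[C@H](O)[C@@]1(C)CC[C@@H](O[Si](C)(C)C(C)(C)C)C1(C)C)C[Si](C)(C)C | intermediate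
14 | trifluoromethanesulfonate of 13 at C5 (not isolated) | CC(C)(C)[Si](C)(C)OC/C=C(/CC[C@H](OS(=O)(=O)C(F)(F)F)[C@@]1(C)CC[C@@H](O[Si](C)(C)C(C)(C)C)C1(C)C)C[Si](C)(C)C | intermediate
15 | 3α,11-bis[(tert-butyldimethylsilyl)oxy]drim-8(12)-ene (5α-H, 9α-H, 10β-CH3) | C=C1CC[C@H]2C(C)(C)[C@H](O[Si](C)(C)C(C)(C)C)CC[C@]2(C)[C@H]1CO[Si](C)(C)C(C)(C)C | intermediate
16 | 3α,11-bis[(tert-butyldimethylsilyl)oxy]drim-8(12)-en-7α-ol | C=C1[C@H](O)C[C@H]2C(C)(C)[C@H](O[Si](C)(C)C(C)(C)C)CC[C@]2(C)[C@H]1CO[Si](C)(C)C(C)(C)C | intermediate
17 | 3α,11-bis[(tert-butyldimethylsilyl)oxy]drima-6,8(12)-diene | C=C1C=C[C@H]2C(C)(C)[C@H](O[Si](C)(C)C(C)(C)C)CC[C@]2(C)[C@H]1CO[Si](C)(C)C(C)(C)C | intermediate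
18 | drima-6,8(12)-diene-3α,11-diol | C=C1C=C[C@H]2C(C)(C)[C@H](O)CC[C@]2(C)[C@H]1CO | intermediate
19 | umbelliferone (7-hydroxy-2H-chromen-2-one) | Oc1ccc2ccc(=O)oc2c1 | starting material
20 | 7-{[(1S,4aR,6R,8aS)-6-hydroxy-5,5,8a-trimethyl-2-methylidene-1,2,4a,5,6,7,8,8a-octahydronaphthalen-1-yl]methoxy}-2H-chromen-2-one | C=C1C=C[C@H]2C(C)(C)[C@H](O)CC[C@]2(C)[C@H]1COc1ccc2ccc(=O)oc2c1 | target

**Step count**
Total: 16 steps. Longest linear sequence: 13 steps (steps 1–6 and 10–16).

**Steps most likely to fail**

1. Step 12 (Proposed new method). What may go wrong: ionisation at C5 that is not coupled to the shift of the C4–C10 bond (proton loss toward C6, or shift of C1 or of the methyl group), or closure of ring B from the wrong face. The fallback changes the trigger to a diazonium ion, whose loss of nitrogen needs no assistance, and uses known reaction types (Demjanov ring enlargement of a cyclopentylcarbinyl amine, allylsilane capture of a tertiary cation). It sets out from ketone 12 and comes back at 15. Ketone 12 is condensed with hydroxylamine (NH2OH·HCl, NaOAc, EtOH, 60 °C) to the oxime F1. The oxime is reduced with LiAlH4 in THF to the primary amine F2 (C5 epimers would form; the (S)-epimer is drawn and would be separated). Deamination of the amine (NaNO2, aqueous AcOH, 0 °C) should then enlarge the ring by the same 1,2-shift, and the allylsilane closes ring B to give 15.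

2. Step 13. What may go wrong: hydrogen abstraction at C9 instead of C7, and over-oxidation of the allylic alcohol to the enone. The fallback removes C12 and puts it back after the ring unsaturation is in place. It sets out from 15 and comes back at 17, so it also bypasses step 14. Ozonolysis of 15 (O3, CH2Cl2, −78 °C; Me2S) gives the 12-nor-8-ketone F3. Kinetic enolisation toward the C7 methylene and dehydrogenation (LiN(iPr)2, then N-tert-butylbenzenesulfinimidoyl chloride, −78 °C) gives the 12-nor-6-en-8-one F4. Wittig methylenation (Ph3P=CH2, toluene) then returns the diene 17.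

3. Step 16. What may go wrong: slow substitution at the β-branched C11, elimination of the oxyphosphonium intermediate toward C9, and ene reaction of the azodicarboxylate with the diene. The fallback replaces the redox condensation by a preformed sulfonate and a Williamson displacement. It sets out from 18 and comes back at 20. Selective triflation of the primary hydroxyl (Tf2O, 2,6-lutidine, CH2Cl2, −78 °C) gives the C11 triflate F5, which is displaced by the caesium salt of 19 (Cs2CO3, DMF, 0 °C) to give 20.

**Further compounds**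
F1 | step 12 | oxime of ketone 12 | CC(C)(C)[Si](C)(C)OC/C=C(/CC/C(=N\O)[C@@]1(C)CC[C@@H](O[Si](C)(C)C(C)(C)C)C1(C)C)C[Si](C)(C)C
F2 | step 12 | (1S,4Z)-6-[(tert-butyldimethylsilyl)oxy]-1-[(1S,3R)-3-[(tert-butyldimethylsilyl)oxy]-1,2,2-trimethylcyclopentyl]-4-[(trimethylsilyl)methyl]hex-4-en-1-amine | CC(C)(C)[Si](C)(C)OC/C=C(/CC[C@H](N)[C@@]1(C)CC[C@@H](O[Si](C)(C)C(C)(C)C)C1(C)C)C[Si](C)(C)C
F3 | step 13 | 3α,11-bis[(tert-butyldimethylsilyl)oxy]-12-nordriman-8-one | O=C1CC[C@H]2C(C)(C)[C@H](O[Si](C)(C)C(C)(C)C)CC[C@]2(C)[C@H]1CO[Si](C)(C)C(C)(C)C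
F4 | step 13 | 3α,11-bis[(tert-butyldimethylsilyl)oxy]-12-nordrim-6-en-8-one | O=C1C=C[C@H]2C(C)(C)[C@H](O[Si](C)(C)C(C)(C)C)CC[C@]2(C)[C@H]1CO[Si](C)(C)C(C)(C)C
F5 | step 16 | 3α-hydroxydrima-6,8(12)-dien-11-yl trifluoromethanesulfonate | C=C1C=C[C@H]2C(C)(C)[C@H](O)CC[C@]2(C)[C@H]1COS(=O)(=O)C(F)(F)F
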